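The earlier runs and the new flask are simulated on assumed constants, noise included.

Late times came first at the meeting: at 10.0 min the east run reads 43.9% and the south-east run 24.9%, and both curves have flattened. The process chemist set these readings aside, since the question sits at 5.0%.

| flask | left-handed substrate | right-handed substrate | solid reagent | catalyst | remark |
|---|---|---|---|---|---|
| north-east | 0.020 M | 0.020 M | 0.022 M | 50 µM | run made earlier |
| east | 0.020 M | 0.020 M | 0.022 M | 79 µM | run made earlier |
| south-east | 0.040 M | 0.040 M | 0.022 M | 36 µM | run made earlier |
| flask | 0.020 M | 0.020 M | 0.0220 M | 36 µM |  |

| north-east: time / min | north-east: left-handed product / % | east: time / min | east: left-handed product / % | south-east: time / min | south-east: left-handed product / % |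
|---|---|---|---|---|---|
| 0.833 | 3.0 | 1.33 | 7.4 | 1.33 | 4.4 |
| 2.00 | 10.1 | 3.00 | 23.1 | 3.00 | 13.7 |
| 4.00 | 26.3 | 6.00 | 39.8 | 6.00 | 22.7 |
| 10.0 | 43.0 | 10.0 | 43.9 | 10.0 | 24.9 |

(readings scatter by 1 percentage point)

- catalyst is single-handed; left-handed substrate and right-handed substrate are mirror images of each other, charged as a racemate, each of them at the stated concentration
- given per volume of solution although it is solid: solid reagent
- at the start none of the solid reagent is in solution

- apparent order in catalyst when 5.0% of the left-handed substrate and right-handed substrate together are converted (percent change of the rate of making left-handed product for one percent more catalyst charged)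
- factor on the rate of making left-handed product when 5.0% of the left-handed substrate and right-handed substrate together are converted if catalyst is charged twice over

The kineticist argued that the curves start S-shaped, so she took conversion near the start to grow with the square of time. The east readings show a power of 1.40, she granted, but that span runs past the asked conversion, to 23.1%.

She proposed the east and south-east runs as a pair. They share a charge of solid reagent and a reading time, 3.00 min. She assumed first order in substrate, so that percent of charge per minute does not carry the substrate. The two readings then give 0.665. This is the percent gain of early conversion at a fixed time for one percent more catalyst charged, the working exponent.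

The process chemist set the scale: 1 if each added catalyst works, 0.5 if catalyst sits mostly in pairs. The reading lies between them, and each reading behind it scatters by 1 percentage point.

My own reckoning as minute-taker follows. On the kineticist's square law, the time to a fixed conversion falls with half the working exponent, and the rate there rises by that same power. So the order is 0.332, and a double charge gives 1.26.

The forecast, which differs from this, says 0.47 and 1.38, from “an order near 0.4–0.5”.

The flask gives:

0.31 for the order and 1.22 for the double charge, at 1.20 min.

    coupling partner + catalyst + left-handed substrate → catalyst + left-handed product (k = 31000 L² mol⁻² s⁻¹)
    coupling partner + catalyst + right-handed substrate → catalyst + right-handed product (k = 580 L² mol⁻² s⁻¹)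
    solid reagent ⇌ coupling partner, rate k3*(cs3 - [coupling partner]) while solid is left; crystals form when [coupling partner] > cs3 (solubility = 15.0 mM, k = 0.00770 s⁻¹)
    2 catalyst ⇌ resting dimer (K = 38000 L mol⁻¹, k = 27000 L mol⁻¹ s⁻¹)

In the flask, catalyst stands at 44.9% free and 55.1% as resting dimer, the resting state, at 0.800 min and still at 80.0 min. The east run read 23.1% at 3.00 min. Carried to this flask's 36 µM, half the working exponent stretches that time to 3.90 min. The flask holds 24.0% left-handed product at 4.00 min.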